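Cuts: after removal of six benzyl ethers and one acetonide, the retrosynthesis breaks U-C4–C4a (ring C of unit U), then U-C2–O1, then the U-C3=C4 alkene that joins the chain to L-C6. Unit L is cut at its C4 oxygen, at C4–C4a and at C2–O1.
Enabling feature: U-C4 is a doubly benzylic CH bonded to C4a of ring A (unit U) and to C6 of ring A (unit L, where O1 is para and O7 ortho to C6). It sits next to the C3 carbinol, which is what remains of a trans-epoxide opened at its benzylic carbon by a ring A tethered through O1–C2.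
Forward order: ring C of unit L (epoxy-arene closure), C4 oxygenation and dioxolane, C6 bromination and vinylation, cross metathesis, epoxidation, aryl ether, ring C of unit U last, deprotection.
Stereochemistry: one Sharpless kinetic resolution feeds both halves. The epoxidised (R)-carbinol gives L-C3 and, after Mitsunobu inversion, L-C2; the recovered (S)-carbinol gives U-C2 after a second Mitsunobu inversion.
L-C4 comes from substrate-controlled hydride delivery; U-C3 and U-C4 come from a reagent-controlled Shi epoxidation and inversion at C4 in the ring closure.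

Key step: step 16

Assumption: flavan numbering is used for both units. The SMILES is read as unit U (2S,3R,4S; 2,3-trans-3,4-trans) and unit L (2R,3R,4R; 2,3-cis-3,4-cis). "Core 16" means acetonide 16 attached through its C6.

Step 1
Reactants: 1 2,3-dihydroxybenzaldehyde
Product: 2 2,3-bis(benzyloxy)benzaldehyde
Conditions: BnBr (2.4 equiv), K2CO3, DMF, 60 °C
Reagents that add atoms: benzyl bromide, BrCc1ccccc1
Why: Williamson ether synthesis, in which both phenoxides are alkylated by the benzylic bromide while the non-enolisable aldehyde is untouched.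

Step 2
Reactants: 2 2,3-bis(benzyloxy)benzaldehyde
Product: 4 2,3-bis(benzyloxy)phenol, via aryl formate 3 (not isolated)
Conditions: mCPBA, CH2Cl2, rt; aq NaHCO3 wash; then K2CO3 (cat.), MeOH, rt
Reagents that add atoms: 3-chloroperoxybenzoic acid, OOC(=O)c1cccc(Cl)c1
Why: Baeyer–Villiger oxidation of an electron-rich benzaldehyde (Dakin-type outcome), in which the alkoxy-substituted aryl group migrates to oxygen, followed by base-catalysed methanolysis of the aryl formate.

Step 3
Reactants: 5 4-(benzyloxy)benzaldehyde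
Product: 6 rac-1-[4-(benzyloxy)phenyl]prop-2-en-1-ol
Conditions: CH2=CHMgBr, THF, 0 °C; then H2O
Reagents that add atoms: vinylmagnesium bromide, C=C[Mg]Br
Why: Grignard 1,2-addition to a non-enolisable aldehyde; the racemate is wanted because each enantiomer serves one half of the target.

Step 4
Reactants: 6 rac-1-[4-(benzyloxy)phenyl]prop-2-en-1-ol
Product: 7 (S)-[4-(benzyloxy)phenyl][(2R)-oxiran-2-yl]methanol (anti epoxy alcohol); 8 (S)-1-[4-(benzyloxy)phenyl]prop-2-en-1-ol (unreacted enantiomer, recovered)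
Conditions: Ti(OiPr)4 (10 mol %), L-(+)-DIPT (15 mol %), t-BuOOH (0.5 equiv), 4 Å MS, CH2Cl2, −20 °C
Reagents that add atoms: tert-butyl hydroperoxide, CC(C)(C)OO
Why: Sharpless kinetic resolution: with L-(+)-DIPT the (R)-carbinol is epoxidised far faster than its mirror image and on the face that gives the anti (erythro) epoxy alcohol, which fixes the future L-C3 as R and leaves L-C2 ready for a later inversion, while the slow (S)-carbinol 8 is kept for unit U.

Step 5
Reactants: 4 2,3-bis(benzyloxy)phenol; 7 (S)-[4-(benzyloxy)phenyl][(2R)-oxiran-2-yl]methanol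
Product: 9 (2R)-2-{(R)-[2,3-bis(benzyloxy)phenoxy][4-(benzyloxy)phenyl]methyl}oxirane
Conditions: n-Bu3P, TMAD, toluene, 0 °C to rt
Reagents that add atoms: none
Why: Mitsunobu etherification: the phenoxide displaces the oxyphosphonium group by SN2 with inversion to give the (R)-configured L-C2, the inductive pull of the neighbouring oxirane disfavouring ionisation, as known for aryl ethers of 1-aryl-2,3-epoxypropanols used in catechin synthesis.

Step 6
Reactants: 9 (2R)-2-{(R)-[2,3-bis(benzyloxy)phenoxy][4-(benzyloxy)phenyl]methyl}oxirane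
Product: 10 (2R,3R)-7,8-bis(benzyloxy)-2-[4-(benzyloxy)phenyl]chroman-3-ol (2,3-cis)
Conditions: AuCl3 (5 mol %), AgOTf (15 mol %), ClCH2CH2Cl, 4 Å MS, 0 °C to rt
Reagents that add atoms: none
Why: Intramolecular Friedel–Crafts alkylation (epoxy-arene cycloalkylation) under cationic trivalent gold catalysis, established for 2-arylchroman-3-ols: the free ortho carbon, para to a benzyloxy group, opens the oxirane at its terminal carbon in the 6-endo mode, so C2 and C3 are not touched and stay cis.

Step 7
Reactants: 10 (2R,3R)-7,8-bis(benzyloxy)-2-[4-(benzyloxy)phenyl]chroman-3-ol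
Product: 11 (2R,3R)-7,8-bis(benzyloxy)-2-[4-(benzyloxy)phenyl]chroman-3-yl acetate
Conditions: Ac2O, pyridine, DMAP (cat.), CH2Cl2, rt
Reagents that add atoms: acetic anhydride, CC(=O)OC(C)=O
Why: Standard DMAP-catalysed acylation, which shields the carbinol from oxidation in the next step.

Step 8
Reactants: 11 (2R,3R)-7,8-bis(benzyloxy)-2-[4-(benzyloxy)phenyl]chroman-3-yl acetate
Product: 13 (2R,3S)-7,8-bis(benzyloxy)-2-[4-(benzyloxy)phenyl]-4-oxochroman-3-yl acetate (2,3-cis), via 4β-alcohol 12 (not isolated)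
Conditions: DDQ (2.5 equiv), CH2Cl2/H2O (10:1), rt
Reagents that add atoms: water, O
Why: DDQ benzylic oxidation as practised on flavan-3-ol ethers: hydride abstraction from C4 gives a cation stabilised by O7 (para to C4a) and O1 (ortho), water adds anti to the 3-acetoxy group, and a second equivalent of DDQ dehydrogenates the electron-rich benzylic alcohol to the aryl ketone.

Step 9
Reactants: 13 (2R,3S)-7,8-bis(benzyloxy)-2-[4-(benzyloxy)phenyl]-4-oxochroman-3-yl acetate
Product: 15 (2R,3R,4R)-7,8-bis(benzyloxy)-2-[4-(benzyloxy)phenyl]chromane-3,4-diol (all-cis), via 4α-hydroxy 3-acetate 14 (not isolated)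
Conditions: NaBH4, THF/MeOH, −20 to 0 °C; then K2CO3 (cat.), MeOH, rt
Reagents that add atoms: none
Why: Substrate-controlled carbonyl reduction: with the 2-aryl group equatorial and the 3-acetoxy group axial, borohydride attacks C4 anti to the axial C3–O bond (polar Felkin–Anh and steric control agree), placing the new hydroxyl cis to O3 and setting L-C4 as R, after which base-catalysed transesterification frees O3.

Step 10
Reactants: 15 (2R,3R,4R)-7,8-bis(benzyloxy)-2-[4-(benzyloxy)phenyl]chromane-3,4-diol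
Product: 16 3,4-O-isopropylidene acetal of 15 (cis-fused dioxolane, configuration as in 15)
Conditions: Me2C(OMe)2, PPTS (cat.), acetone, rt
Reagents that add atoms: 2,2-dimethoxypropane, COC(C)(C)OC
Why: Acid-catalysed transketalisation, possible only for the 3,4-cis diol, gives a dioxolane that tolerates base, palladium, ruthenium and dioxirane chemistry.

Step 11
Reactants: 16 3,4-O-isopropylidene acetal of 15
Product: 17 6-bromo derivative of 16
Conditions: NBS (1.0 equiv), CH2Cl2, −20 °C, dark
Reagents that add atoms: N-bromosuccinimide, O=C1CCC(=O)N1Br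
Why: Electrophilic aromatic bromination: C6 is para to O1 and ortho to O7 and is therefore the most activated free position of the pyrogallol-type ring A, ahead of C5 and of the monoalkoxy ring B.

Step 12
Reactants: 17 6-bromo derivative of 16
Product: 18 6-vinyl derivative of 16
Conditions: vinylboronic acid pinacol ester, Pd(OAc)2 (5 mol %), SPhos (10 mol %), K3PO4, toluene/H2O, 80 °C
Reagents that add atoms: vinylboronic acid pinacol ester, C=CB1OC(C)(C)C(C)(C)O1
Why: Suzuki–Miyaura vinylation, with a bulky electron-rich biarylphosphine to drive oxidative addition of the hindered, electron-rich aryl bromide.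

Step 13
Reactants: 18 6-vinyl derivative of 16; 8 (S)-1-[4-(benzyloxy)phenyl]prop-2-en-1-ol
Product: 19 (1S,2E)-1-[4-(benzyloxy)phenyl]-3-(core 16)prop-2-en-1-ol
Conditions: 8 (2.5 equiv), second-generation Hoveyda–Grubbs catalyst (5 mol %), 1,4-benzoquinone (10 mol %), CH2Cl2, 40 °C
Reagents that add atoms: none
Why: Olefin cross metathesis of a styrene with a secondary allylic alcohol, which is E-selective on thermodynamic grounds and leaves the carbinol stereocentre alone, benzoquinone suppressing isomerisation by ruthenium hydrides.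

Step 14
Reactants: 19 (1S,2E)-1-[4-(benzyloxy)phenyl]-3-(core 16)prop-2-en-1-ol
Product: 20 (1R,2S,3S)-1-[4-(benzyloxy)phenyl]-2,3-epoxy-3-(core 16)propan-1-ol (syn, trans-epoxide; carbinol carbon spatially unchanged, descriptor altered by priorities only)
Conditions: L-fructose-derived Shi ketone (30 mol %), KHSO5 (as 2KHSO5·KHSO4·K2SO4), K2CO3, Bu4NHSO4 (cat.), MeCN/CH2(OMe)2/aq Na2B4O7 buffer (pH 10.5), 0 °C
Reagents that add atoms: potassium peroxymonosulfate, [K+].[O-]S(=O)(=O)OO
Why: Shi epoxidation: the chiral dioxirane attacks the trans-alkene through a spiro transition state under reagent control, and since the D-fructose-derived ketone turns trans-β-methylstyrene into its (R,R)-oxide the mirror-image ketone should give the (S,S)-oxirane, that is the syn (threo) epoxy alcohol that hydroxyl-directed titanium or vanadium epoxidations do not favour, while the basic buffer protects an epoxide whose aryl ring has oxygen ortho and para.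

Step 15
Reactants: 20 (1R,2S,3S)-1-[4-(benzyloxy)phenyl]-2,3-epoxy-3-(core 16)propan-1-ol; 4 2,3-bis(benzyloxy)phenol
Product: 21 2,3-bis(benzyloxy)phenyl ether of the C1 epimer of 20 (U-C2 S, U-C3 R, U-C4 S; anti ether, trans-epoxide)
Conditions: 4 (1.5 equiv), n-Bu3P, TMAD, toluene, 0 °C to rt; chromatography on Et3N-deactivated silica
Reagents that add atoms: none
Why: Mitsunobu etherification with SN2 inversion converts the (R)-carbinol into the (S)-configured U-C2 aryl ether, turning the syn epoxy alcohol into the anti ether that maps onto a 2,3-trans ring, under essentially neutral conditions that spare the epoxide.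

Step 16
Reactants: 21 2,3-bis(benzyloxy)phenyl ether (U-C2 S, U-C3 R, U-C4 S; trans-epoxide)
Product: 22 protected biflavanoid: six benzyl ethers, unit L acetonide, free U-C3 hydroxyl; unit U 2,3-trans-3,4-trans with C2 S and C3 R
Conditions: BF3·OEt2 (0.2 equiv), CH2Cl2 (0.005 M), 4 Å MS, −78 °C; Et3N quench
Reagents that add atoms: none
Why: BF3 binds the epoxide oxygen and the C4–O bond lengthens because the charge developing at U-C4 is delocalised into ring A of unit L, whose O1 is para and whose 7-benzyloxy group is ortho to C6. The only free ortho carbon of the tethered 2,3-bis(benzyloxy)phenyl ether, para to the future 7-benzyloxy group, attacks C4 from the side away from the departing oxygen and rearomatises; this is an intramolecular Friedel–Crafts alkylation of the epoxy-arene type, known for aryl ethers of trans-3-aryl-2,3-epoxy alcohols, which give trans-4-arylchroman-3-ols. Ring C of unit U closes in the 6-endo-tet mode. The one new stereocentre, U-C4, is fixed by inversion of the epoxide carbon set in step 14, and if the opening becomes carbocation-like the chair-like closure with the C2 aryl, C3 oxygen and C4 aryl groups all equatorial leads to the same 2,3-trans-3,4-trans ring. The step needs attack at C4 and not at C3 (5-exo), which the benzylic stabilisation secures, and it needs the epoxide to react before the benzylic dioxolane of unit L, which ring strain, low temperature and a substoichiometric Lewis acid secure. Any reversible C4–O ionisation in that dioxolane can only re-close to the same cis-fused ring.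

Step 17
Reactants: 22 protected biflavanoid
Product: 23 hexa-O-benzyl ether of the target (L-3,4-diol and U-3-ol free)
Conditions: AcOH/THF/H2O (4:1:1), 40 °C
Reagents that add atoms: none
Why: Mild acid hydrolysis of an isopropylidene acetal, which proceeds by O–CMe2 cleavage so that the C3–O and C4–O bonds keep their configuration, the benzyl ethers preventing quinone methide formation in ring A of unit L.

Step 18
Reactants: 23 hexa-O-benzyl ether of the target
Product: 24 (2R,3R,4R)-2-(4-hydroxyphenyl)-6-[(2S,3R,4S)-3,7,8-trihydroxy-2-(4-hydroxyphenyl)chroman-4-yl]chromane-3,4,7,8-tetrol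
Conditions: H2 (1 atm), Pd(OH)2/C, THF/MeOH, rt
Reagents that add atoms: none
Why: Catalytic hydrogenolysis of aryl benzyl ethers under neutral conditions, the usual last step for benzylated proanthocyanidins, in which the secondary benzylic C–O and C–C bonds of the flavan rings react much more slowly.

Compound list
1 | 2,3-dihydroxybenzaldehyde | O=Cc1cccc(O)c1O | starting material
2 | 2,3-bis(benzyloxy)benzaldehyde | O=Cc1cccc(OCc2ccccc2)c1OCc1ccccc1 | intermediate
3 | 2,3-bis(benzyloxy)phenyl formate | O=COc1cccc(OCc2ccccc2)c1OCc1ccccc1 | intermediate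
4 | 2,3-bis(benzyloxy)phenol | Oc1cccc(OCc2ccccc2)c1OCc1ccccc1 | intermediate
5 | 4-(benzyloxy)benzaldehyde | O=Cc1ccc(OCc2ccccc2)cc1 | starting material
6 | rac-1-[4-(benzyloxy)phenyl]prop-2-en-1-ol | OC(C=C)c1ccc(OCc2ccccc2)cc1 | intermediate
7 | (S)-[4-(benzyloxy)phenyl][(2R)-oxiran-2-yl]methanol | O[C@@H](c1ccc(OCc2ccccc2)cc1)[C@H]1CO1 | intermediate
8 | (S)-1-[4-(benzyloxy)phenyl]prop-2-en-1-ol | O[C@H](c1ccc(OCc2ccccc2)cc1)C=C | intermediate
9 | (2R)-2-{(R)-[2,3-bis(benzyloxy)phenoxy][4-(benzyloxy)phenyl]methyl}oxirane | c1ccc(OCc2ccccc2)c(OCc2ccccc2)c1O[C@H](c1ccc(OCc2ccccc2)cc1)[C@H]1CO1 | intermediate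
10 | (2R,3R)-7,8-bis(benzyloxy)-2-[4-(benzyloxy)phenyl]chroman-3-ol | c1cc2c(c(OCc3ccccc3)c1OCc1ccccc1)O[C@H](c1ccc(OCc3ccccc3)cc1)[C@H](O)C2 | intermediate
11 | (2R,3R)-7,8-bis(benzyloxy)-2-[4-(benzyloxy)phenyl]chroman-3-yl acetate | c1cc2c(c(OCc3ccccc3)c1OCc1ccccc1)O[C@H](c1ccc(OCc3ccccc3)cc1)[C@H](OC(C)=O)C2 | intermediate
12 | (2R,3R,4S)-7,8-bis(benzyloxy)-2-[4-(benzyloxy)phenyl]-4-hydroxychroman-3-yl acetate (2,3-cis-3,4-trans) | c1cc2c(c(OCc3ccccc3)c1OCc1ccccc1)O[C@H](c1ccc(OCc3ccccc3)cc1)[C@H](OC(C)=O)[C@H]2O | intermediate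
13 | (2R,3S)-7,8-bis(benzyloxy)-2-[4-(benzyloxy)phenyl]-4-oxochroman-3-yl acetate (2,3-cis) | c1cc2c(c(OCc3ccccc3)c1OCc1ccccc1)O[C@H](c1ccc(OCc3ccccc3)cc1)[C@H](OC(C)=O)C2=O | intermediate
14 | (2R,3R,4R)-7,8-bis(benzyloxy)-2-[4-(benzyloxy)phenyl]-4-hydroxychroman-3-yl acetate (all-cis) | c1cc2c(c(OCc3ccccc3)c1OCc1ccccc1)O[C@H](c1ccc(OCc3ccccc3)cc1)[C@H](OC(C)=O)[C@@H]2O | intermediate
15 | (2R,3R,4R)-7,8-bis(benzyloxy)-2-[4-(benzyloxy)phenyl]chromane-3,4-diol (all-cis) | c1cc2c(c(OCc3ccccc3)c1OCc1ccccc1)O[C@H](c1ccc(OCc3ccccc3)cc1)[C@H](O)[C@@H]2O | intermediate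
16 | 3,4-O-isopropylidene acetal of 15 | c1cc2c(c(OCc3ccccc3)c1OCc1ccccc1)O[C@H](c1ccc(OCc3ccccc3)cc1)[C@@H]3OC(C)(C)O[C@H]23 | intermediate
17 | 6-bromo derivative of 16 | Brc1cc2c(c(OCc3ccccc3)c1OCc1ccccc1)O[C@H](c1ccc(OCc3ccccc3)cc1)[C@@H]3OC(C)(C)O[C@H]23 | intermediate
18 | 6-vinyl derivative of 16 | C=Cc1cc2c(c(OCc3ccccc3)c1OCc1ccccc1)O[C@H](c1ccc(OCc3ccccc3)cc1)[C@@H]3OC(C)(C)O[C@H]23 | intermediate
19 | (1S,2E)-1-[4-(benzyloxy)phenyl]-3-(core 16)prop-2-en-1-ol | O[C@H](c1ccc(OCc2ccccc2)cc1)/C=C/c1cc2c(c(OCc3ccccc3)c1OCc1ccccc1)O[C@H](c1ccc(OCc3ccccc3)cc1)[C@@H]3OC(C)(C)O[C@H]23 | intermediate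
20 | (1R,2S,3S)-1-[4-(benzyloxy)phenyl]-2,3-epoxy-3-(core 16)propan-1-ol (syn, trans-epoxide) | O[C@H](c1ccc(OCc2ccccc2)cc1)[C@@H]1O[C@H]1c1cc2c(c(OCc3ccccc3)c1OCc1ccccc1)O[C@H](c1ccc(OCc3ccccc3)cc1)[C@@H]3OC(C)(C)O[C@H]23 | intermediate
21 | 2,3-bis(benzyloxy)phenyl ether of the C1 epimer of 20 (key-step precursor) | c1ccc(OCc2ccccc2)c(OCc2ccccc2)c1O[C@@H](c1ccc(OCc2ccccc2)cc1)[C@@H]1O[C@H]1c1cc2c(c(OCc3ccccc3)c1OCc1ccccc1)O[C@H](c1ccc(OCc3ccccc3)cc1)[C@@H]3OC(C)(C)O[C@H]23 | intermediate
22 | protected biflavanoid (six benzyl ethers, unit L acetonide, free U-C3 hydroxyl; key-step product) | C(c1ccccc1)Oc1ccc(cc1)[C@H]2Oc3c(cc([C@H]4c5ccc(OCc7ccccc7)c(OCc7ccccc7)c5O[C@@H](c5ccc(OCc7ccccc7)cc5)[C@@H]4O)c(OCc4ccccc4)c3OCc3ccccc3)[C@@H](OC(C)(C)O6)[C@H]26 | intermediate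
23 | hexa-O-benzyl ether of the target | C(c1ccccc1)Oc1ccc(cc1)[C@H]2Oc3c(cc([C@H]4c5ccc(OCc7ccccc7)c(OCc7ccccc7)c5O[C@@H](c5ccc(OCc7ccccc7)cc5)[C@@H]4O)c(OCc4ccccc4)c3OCc3ccccc3)[C@@H](O)[C@H]2O | intermediate
24 | (2R,3R,4R)-2-(4-hydroxyphenyl)-6-[(2S,3R,4S)-3,7,8-trihydroxy-2-(4-hydroxyphenyl)chroman-4-yl]chromane-3,4,7,8-tetrol | Oc1ccc([C@H]2Oc3c(cc([C@H]4c5ccc(O)c(O)c5O[C@@H](c5ccc(O)cc5)[C@@H]4O)c(O)c3O)[C@@H](O)[C@H]2O)cc1 | target

Total step count: 18. Longest linear sequence: 16 steps (steps 3 to 18, from 5).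

Steps most likely to fail

**Step 16 (ring closure).**
- What may go wrong: the charge building at U-C4 may be released by a 1,2-hydride shift from C3 (Meinwald-type rearrangement) or by stray nucleophiles before ring A closes. The Lewis acid may also erode the dioxolane.
- Fallback: the strain-driven opening is separated from the C–C bond formation. Setting out from 21, thiophenol with Et3N in THF opens the epoxide at its benzylic carbon under basic conditions to give the β-hydroxy sulfide F1.
- AgBF4 with 2,6-di-tert-butylpyridine in CH2Cl2 at −40 °C then removes the thiolate, as is done with 4-sulfanylflavan-3-ols. The benzylic cation, now flanked by a neutral hydroxyl and not by a boron-bound alkoxide, is captured by ring A through the same all-equatorial chair. The route is rejoined at 22.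

**Step 15 (Mitsunobu etherification of 20).**
- What may go wrong: the oxyphosphonium group sits on a 4-benzyloxybenzylic carbon, so ionisation may compete with direct displacement and erode the inversion. The phenol may also open the acid-sensitive epoxide.
- Fallback: the C2–O1 bond is made before the epoxide exists and without a carbinol leaving group. Setting out from 5, Horner–Wadsworth–Emmons olefination (triethyl phosphonoacetate, NaH) gives ethyl (E)-3-[4-(benzyloxy)phenyl]acrylate F2.
- DIBAL-H reduction gives (E)-3-[4-(benzyloxy)phenyl]prop-2-en-1-ol F3, and methyl chloroformate with pyridine gives the cinnamyl methyl carbonate F4.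
- Iridium-catalysed asymmetric allylic etherification ([Ir(cod)Cl]2, chiral phosphoramidite, lithium phenoxide of 4, THF) gives the branched (R)-allyl aryl ether F5.
- Cross metathesis of F5 with styrene 18 under the conditions of step 13 gives the (E)-1,3-diarylallyl aryl ether F6. The Shi epoxidation of step 14 converts F6 into 21, where the route is rejoined.

**Step 8 (DDQ oxidation at L-C4).**
- What may go wrong: hydride abstraction may be slow on a ring A that carries only O7 and O1 as effective donors and has a withdrawing 3-acetoxy neighbour. It may also compete with abstraction at C2, which is benzylic to the 4-benzyloxyphenyl ring and α to O1.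
- Fallback: the C4 carbonyl is brought in by acylation, which also bypasses step 6. Setting out from 9, KOH in DMSO/H2O opens the oxirane at its terminal carbon to give (2R,3R)-3-[2,3-bis(benzyloxy)phenoxy]-3-[4-(benzyloxy)phenyl]propane-1,2-diol F7.
- TEMPO with PhI(OAc)2 in MeCN/H2O oxidises the primary alcohol to the α-hydroxy acid F8, and Ac2O with pyridine gives the α-acetoxy acid F9.
- Trifluoroacetic anhydride in CH2Cl2 at 0 °C closes the chromanone by intramolecular Friedel–Crafts acylation at the carbon para to the benzyloxy group. The route is rejoined at 13.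

Further compounds
F1 | step 16 | (2S,3S)-3-[2,3-bis(benzyloxy)phenoxy]-3-[4-(benzyloxy)phenyl]-1-(core 16)-1-(phenylsulfanyl)propan-2-ol, C1 inverted relative to the epoxide carbon of 21 | c1ccc(OCc2ccccc2)c(OCc2ccccc2)c1O[C@@H](c1ccc(OCc2ccccc2)cc1)[C@H](O)[C@H](Sc1ccccc1)c1cc2c(c(OCc3ccccc3)c1OCc1ccccc1)O[C@H](c1ccc(OCc3ccccc3)cc1)[C@@H]3OC(C)(C)O[C@H]23
F2 | step 15 | ethyl (E)-3-[4-(benzyloxy)phenyl]acrylate | CCOC(=O)/C=C/c1ccc(OCc2ccccc2)cc1
F3 | step 15 | (E)-3-[4-(benzyloxy)phenyl]prop-2-en-1-ol | OC/C=C/c1ccc(OCc2ccccc2)cc1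
F4 | step 15 | (E)-3-[4-(benzyloxy)phenyl]prop-2-en-1-yl methyl carbonate | COC(=O)OC/C=C/c1ccc(OCc2ccccc2)cc1
F5 | step 15 | (R)-1,2-bis(benzyloxy)-3-({1-[4-(benzyloxy)phenyl]prop-2-en-1-yl}oxy)benzene | c1ccc(OCc2ccccc2)c(OCc2ccccc2)c1O[C@@H](c1ccc(OCc2ccccc2)cc1)C=C
F6 | step 15 | (R,E)-1,2-bis(benzyloxy)-3-({1-[4-(benzyloxy)phenyl]-3-(core 16)prop-2-en-1-yl}oxy)benzene | c1ccc(OCc2ccccc2)c(OCc2ccccc2)c1O[C@@H](c1ccc(OCc2ccccc2)cc1)/C=C/c1cc2c(c(OCc3ccccc3)c1OCc1ccccc1)O[C@H](c1ccc(OCc3ccccc3)cc1)[C@@H]3OC(C)(C)O[C@H]23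
F7 | step 8 | (2R,3R)-3-[2,3-bis(benzyloxy)phenoxy]-3-[4-(benzyloxy)phenyl]propane-1,2-diol | c1ccc(OCc2ccccc2)c(OCc2ccccc2)c1O[C@H](c1ccc(OCc2ccccc2)cc1)[C@H](O)CO
F8 | step 8 | (2S,3R)-3-[2,3-bis(benzyloxy)phenoxy]-3-[4-(benzyloxy)phenyl]-2-hydroxypropanoic acid | c1ccc(OCc2ccccc2)c(OCc2ccccc2)c1O[C@H](c1ccc(OCc2ccccc2)cc1)[C@H](O)C(=O)O
F9 | step 8 | (2S,3R)-2-acetoxy-3-[2,3-bis(benzyloxy)phenoxy]-3-[4-(benzyloxy)phenyl]propanoic acid | c1ccc(OCc2ccccc2)c(OCc2ccccc2)c1O[C@H](c1ccc(OCc2ccccc2)cc1)[C@H](OC(C)=O)C(=O)O
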